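0.0909 was my first number: the load factor, the new charge of free catalyst over the usual one, which is the factor a rate first order in catalyst takes at fixed substrate and reagent fractions.

all flasks: left-handed substrate 0.33 M; right-handed substrate 0.33 M

| flask | reagent | free catalyst | remark |
|---|---|---|---|
| west | 0.33 M | 33 mM | run made earlier |
| north-east | 0.49 M | 33 mM | run made earlier |
| north | 0.66 M | 66 mM | run made earlier |
| flask | 0.660 M | 33 mM |  |

| run | time / h | left-handed product / % | left-handed substrate / % |
|---|---|---|---|
| west | 0.833 | 8.9 | 39.1 |
| west | 2.50 | 15.9 | 28.2 |
| west | 4.00 | 22.2 | 26.2 |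
| west | 6.00 | 25.2 | 23.2 |
| west | 10.0 | 28.6 | 20.5 |
| west | 12.0 | 27.7 | 20.7 |
| north-east | 2.00 | 20.3 | 25.1 |
| north-east | 4.00 | 32.8 | 19.5 |
| north-east | 6.00 | 34.5 | 15.7 |
| north-east | 8.00 | 37.0 | 13.2 |
| north-east | 10.0 | 37.4 | 11.3 |
| north-east | 12.0 | 37.7 | 12.7 |
| north | 2.50 | 41.1 | 7.2 |
| north | 5.00 | 46.2 | 4.0 |
| north | 8.00 | 45.6 | 2.5 |
| north | 10.0 | 49.5 | 1.5 |
| north | 12.0 | 48.3 | 2.9 |

(readings scatter by 1 percentage point)

- free catalyst is single-handed; left-handed substrate and right-handed substrate are mirror images of each other, charged as a racemate, each of them at the stated concentration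
- the earlier runs were read with a standard deviation of 1 percentage point
- what may be going on: free catalyst + left-handed substrate <-> catalyst intermediate A; free catalyst + right-handed substrate <-> catalyst intermediate B; reagent + catalyst intermediate A -> free catalyst + left-handed product; reagent + catalyst intermediate B -> free catalyst + right-handed product; 2 reagent -> homo dimer; 2 free catalyst <-> resting dimer
- what is bound to the catalyst counts as converted

- factor on the rate of making left-handed product when 20 % of the left-handed substrate and right-handed substrate together are converted if free catalyst is charged twice over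
- factor on the rate when 20 % of the left-handed substrate and right-handed substrate together are converted if free catalyst is charged at 3.0 mM instead

The runs came next. At 2.50 h the left-handed product stood at 15.9 % in the west run and 41.1 % in the north run, with reagent and free catalyst both doubled. But those readings lie at different conversions and two settings differ between the runs, so they gave me no clean order in catalyst.

So I asked what a fixed conversion keeps. The unconverted fraction of the two substrates together is the same there, but at first order the wait for that conversion stretches by 11.0, and the step to homo dimer consumes reagent without any catalyst. A longer wait therefore leaves a smaller reagent fraction at the mark. My reckoning put the factor for 3.0 mM below 0.0909 and the factor for twice the charge above 2, though I put no figure on the loss.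

The forecast gave 1.8 (range 1.5 to 2.05) and 0.07 (range 0.04 to 0.14), holding that at the low charge “dimerisation has consumed perhaps half the reagent”. It put the doubled charge below 2, where I put it above.

The simulation gave 2.20 and 0.0437.

    free catalyst + left-handed substrate ⇌ catalyst intermediate A (K = 7.60 M⁻¹, k = 14.0 M⁻¹ min⁻¹)
    free catalyst + right-handed substrate ⇌ catalyst intermediate B (K = 9.10 M⁻¹, k = 4.80 M⁻¹ min⁻¹)
    reagent + catalyst intermediate A → free catalyst + left-handed product (k = 0.350 M⁻¹ min⁻¹)
    reagent + catalyst intermediate B → free catalyst + right-handed product (k = 0.160 M⁻¹ min⁻¹)
    2 reagent → homo dimer (k = 0.00150 M⁻¹ min⁻¹)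
    2 free catalyst ⇌ resting dimer (K = 23.0 M⁻¹, k = 0.560 M⁻¹ min⁻¹)

Against the load factor 0.0909, 0.0437 leaves 0.481, about half, and against 2, 2.20 leaves 1.10. In the flask at 33 mM the mark came after 0.466 h, with 43.3 % of the catalyst as catalyst intermediate B and 34.0 % as catalyst intermediate A, and left-handed product forming at 0.124 M h⁻¹. Reagent then fell to 62.7 % of its charge at 1.00 h, 17.9 % at 5.00 h and 6.53 % at 10.0 h, while homo dimer reached 0.0479 M.

The runs are simulated from invented constants; the scatter is artificial.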